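## Retrosynthetic overview
1. Waltherione H (21) comes from the N‑hydroxy‑pyridone by O‑methylation. That in turn comes from the 4‑pyranone by hydroxylamine ring exchange. The 8‑OMe comes from methylation of the 5,8‑cis alcohol, which a ketoreductase makes from the 8‑ketone.
2. The tetrahydrochromone comes from a 2‑acylcyclohexanone β‑diketone by Baker–Venkataraman acetyl transfer and cyclodehydration. The acetyl group supplies the 2‑Me.
3. The β‑diketone comes from the regiospecific zinc enolate of a Cu‑catalysed asymmetric conjugate addition (ACA) of (5‑phenylpentyl)2Zn to cyclohexenone. The dialkylzinc is made in situ from the Grignard reagent 2. The ACA sets C5, the first stereocentre. The enolate is trapped as an aldol with benzyloxyacetaldehyde, and the C8 oxygen is added at the only remaining CH2 α‑carbon.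
4. Rings are formed in the order carbocycle (ACA), then 4‑pyranone, then 4‑pyridone.

**Assumptions**
- All starting materials are commercial.
- The (S,R,R)‑phosphoramidite gives the (S)‑3‑alkylcyclohexanone, as it does for Et2Zn. The ligand enantiomer is swapped if chiral HPLC shows the other enantiomer.
- A commercial KRED panel contains a variant that gives the (8R)‑alcohol (cis to the 5S chain).

## Route

**Step 1**
Reactants: 1 (1‑bromo‑5‑phenylpentane)
Product: 2 (5‑phenylpentylmagnesium bromide)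
Conditions: Mg turnings (1.2 equiv), I2 (cat.), THF, 25 → 60 °C
Reagents that add atoms: magnesium, [Mg]
Why: Oxidative insertion of Mg into the C–Br bond (Grignard formation) gives the C11 organometallic. Each molecule of 2 carries one 5‑phenylpentyl group, which is all that each molecule of product 5 needs.

**Step 2**
Reactants: 3 (cyclohex‑2‑en‑1‑one), 2, 4 (2‑(benzyloxy)acetaldehyde)
Product: 5 ((3S)‑2‑[2‑(benzyloxy)‑1‑hydroxyethyl]‑3‑(5‑phenylpentyl)cyclohexan‑1‑one, mixture at C2 and the carbinol carbon)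
Conditions: (i) 2 (2.6 equiv), ZnCl2 (1.3 equiv), THF, 0 °C, 30 min; swap solvent to PhMe and filter off MgBrCl to give ca. 1.3 equiv of (5‑phenylpentyl)2Zn. (ii) Cu(OTf)2 (2 mol%), (S,R,R)‑phosphoramidite (4 mol%), 3, PhMe, −30 °C, 3 h. (iii) 4 (1.5 equiv), −30 → 0 °C
Reagents that add atoms: none
Why: Transmetalation of two equivalents of 2 with ZnCl2 gives the dialkylzinc, one alkyl group of which is transferred. The Cu/phosphoramidite ACA sets C3 (the future C5) as S. The resulting zinc enolate is regiospecific at C2 (the future C4a), so it adds to the aldehyde there (tandem ACA–aldol). The C2 and carbinol centres are destroyed at Step 7.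

**Step 3**
Reactants: 5
Product: 6 (triethylsilyl ether of 5)
Conditions: TESOTf, 2,6‑lutidine, CH2Cl2, −78 → 0 °C
Reagents that add atoms: triethylsilyl triflate, CC[Si](CC)(CC)OS(=O)(=O)C(F)(F)F
Why: Silylation masks the aldol OH so that it survives the enolate chemistry of Step 4.

**Step 4**
Reactants: 6
Product: 7 ((3S)‑6‑hydroxy‑2‑[2‑(benzyloxy)‑1‑(triethylsilyloxy)ethyl]‑3‑(5‑phenylpentyl)cyclohexan‑1‑one, epimeric mixture)
Conditions: LDA, THF, −78 °C; then Davis oxaziridine, −78 °C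
Reagents that add atoms: (±)‑trans‑2‑(phenylsulfonyl)‑3‑phenyloxaziridine, O=S(=O)(c1ccccc1)N1OC1c1ccccc1
Why: C2 is now tertiary and hindered, so kinetic LDA deprotonation occurs only at C6 (the future C8). Davis α‑hydroxylation of that enolate installs the C8 oxygen, whose configuration is reset later.

**Step 5**
Reactants: 7
Product: 8 (6‑TBS ether of 7)
Conditions: TBSOTf, 2,6‑lutidine, CH2Cl2, −78 → 0 °C
Reagents that add atoms: tert‑butyldimethylsilyl triflate, CC(C)(C)[Si](C)(C)OS(=O)(=O)C(F)(F)F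
Why: A TBS ether is more robust than the TES ether and survives the later acid, base and hydrogenolysis steps. The two silyl groups can be removed selectively.

**Step 6**
Reactants: 8
Product: 9 (free carbinol, 6‑OTBS retained)
Conditions: PPTS (0.2 equiv), MeOH, 0 → 25 °C
Reagents that add atoms: none
Why: Mild acidic methanolysis cleaves the TES ether much faster than the secondary TBS ether.

**Step 7**
Reactants: 9
Product: 10 ((3S)‑6‑(TBSO)‑2‑[(benzyloxy)acetyl]‑3‑(5‑phenylpentyl)cyclohexan‑1‑one, largely enolised β‑diketone)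
Conditions: Dess–Martin periodinane, NaHCO3, CH2Cl2, 25 °C
Reagents that add atoms: none
Why: DMP oxidation of the β‑hydroxy ketone gives the 1,3‑diketone, and the C2 stereocentre is lost by enolisation.

**Step 8**
Reactants: 10
Product: 11 ((3S)‑2‑[(benzyloxy)acetyl]‑6‑(TBSO)‑3‑(5‑phenylpentyl)cyclohex‑1‑en‑1‑yl acetate)
Conditions: Ac2O, Et3N, DMAP (cat.), CH2Cl2, 0 → 25 °C
Reagents that add atoms: acetic anhydride, CC(=O)OC(C)=O
Why: O‑Acylation of the ring enol gives the enol ester needed for Baker–Venkataraman acyl transfer. DMAP lets the acetyl group equilibrate between the two enolate oxygens, and the ring‑O acetate is the isomer that is consumed in Step 9.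

**Step 9**
Reactants: 11
Product: 12 ((3S)‑2‑[2‑(benzyloxy)‑3‑oxobutanoyl]‑6‑(TBSO)‑3‑(5‑phenylpentyl)cyclohexan‑1‑one, 1,3,5‑triketone)
Conditions: t‑BuOK (2 equiv), THF, 0 °C, then aq. NH4Cl
Reagents that add atoms: none
Why: Baker–Venkataraman rearrangement: the enolate of the CH2OBn ketone attacks the enol acetate through a six‑membered transition state, moving the acetyl group from O to C. This supplies C2 and its methyl.

**Step 10**
Reactants: 12
Product: 13 ((5S)‑3‑(benzyloxy)‑8‑(TBSO)‑2‑methyl‑5‑(5‑phenylpentyl)‑5,6,7,8‑tetrahydro‑4H‑chromen‑4‑one, C8 epimeric)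
Conditions: TsOH·H2O (0.2 equiv), PhMe, 80 °C
Reagents that add atoms: none
Why: Acid‑catalysed cyclodehydration of the 1,3,5‑triketone closes the 4‑pyranone ring. Any TBS loss is harmless because the C8 oxygen is carried forward as the free alcohol at Step 13 anyway.

**Step 11**
Reactants: 13
Product: 14 ((5S)‑8‑(TBSO)‑3‑hydroxy‑2‑methyl‑5‑(5‑phenylpentyl)‑5,6,7,8‑tetrahydro‑4H‑chromen‑4‑one)
Conditions: H2 (1 atm), 10% Pd/C, EtOAc, 25 °C, 1 h
Reagents that add atoms: none
Why: Hydrogenolysis of the maltol‑type benzyl ether under mild conditions leaves the pyranone, the TBS ether and the phenyl ring intact.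

**Step 12**
Reactants: 14
Product: 15 ((5S)‑8‑(TBSO)‑3‑methoxy‑2‑methyl‑5‑(5‑phenylpentyl)‑5,6,7,8‑tetrahydro‑4H‑chromen‑4‑one)
Conditions: MeI, K2CO3, acetone, 25 °C
Reagents that add atoms: methyl iodide, CI
Why: The acidic, maltol‑like 3‑OH is alkylated selectively, giving the 3‑OMe.

**Step 13**
Reactants: 15
Product: 16 ((5S)‑8‑hydroxy‑3‑methoxy‑2‑methyl‑5‑(5‑phenylpentyl)‑5,6,7,8‑tetrahydro‑4H‑chromen‑4‑one, C8 epimeric)
Conditions: HF·pyridine, THF/pyridine, 0 → 25 °C
Reagents that add atoms: none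
Why: Fluoride desilylation is neutral enough to avoid epimerising or eliminating the pyranone.

**Step 14**
Reactants: 16
Product: 17 ((5S)‑3‑methoxy‑2‑methyl‑5‑(5‑phenylpentyl)‑6,7‑dihydro‑4H‑chromene‑4,8(5H)‑dione)
Conditions: Dess–Martin periodinane, NaHCO3, CH2Cl2, 25 °C
Reagents that add atoms: none
Why: Oxidation removes the uncontrolled C8 configuration, so both C8 epimers converge on one ketone that carries only the C5 (S) centre.

**Step 15**
Reactants: 17
Product: 18 ((5S,8R)‑8‑hydroxy‑3‑methoxy‑2‑methyl‑5‑(5‑phenylpentyl)‑5,6,7,8‑tetrahydro‑4H‑chromen‑4‑one)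
Conditions: KRED (NADPH‑dependent ketoreductase, (R)‑selective panel hit), NADP+ (cat.), glucose, glucose dehydrogenase, KPi pH 7.0/DMSO 8:2, 30 °C, 24 h
Reagents that add atoms: none
Why: Enzymatic asymmetric ketone reduction (oxidoreductase) delivers hydride to one face of the C8 carbonyl, giving the (8R) alcohol cis to the (5S) chain. The enzyme's face selectivity overrides the remote C5 stereocentre.

**Step 16**
Reactants: 18
Product: 19 ((5S,8R)‑3,8‑dimethoxy‑2‑methyl‑5‑(5‑phenylpentyl)‑5,6,7,8‑tetrahydro‑4H‑chromen‑4‑one)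
Conditions: MeI, Ag2O, DMF, 25 °C, dark
Reagents that add atoms: methyl iodide, CI
Why: Purdie‑type methylation under neutral conditions avoids base‑mediated epimerisation at C8 and deprotonation of the 2‑methyl group.

**Step 17**
Reactants: 19
Product: 20 ((5S,8R)‑1‑hydroxy‑3,8‑dimethoxy‑2‑methyl‑5‑(5‑phenylpentyl)‑5,6,7,8‑tetrahydroquinolin‑4(1H)‑one)
Conditions: NH2OH·HCl (5 equiv), NaHCO3, EtOH/H2O, 80 °C, sealed tube
Reagents that add atoms: hydroxylamine, NO
Why: Hydroxylamine adds in conjugate fashion to the vinylogous ester, opens the pyranone and recloses it as the N‑hydroxy‑4‑pyridone (4‑pyranone→4‑pyridone exchange), forming the third ring.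

**Step 18**
Reactants: 20
Product: 21 (Waltherione H)
Conditions: MeI, K2CO3, DMF, 25 °C
Reagents that add atoms: methyl iodide, CI
Why: Alkylation of the acidic N–OH oxygen gives the N‑methoxy‑4‑pyridone.

## Compound list
1 | 1‑bromo‑5‑phenylpentane | BrCCCCCc1ccccc1 | starting material
2 | 5‑phenylpentylmagnesium bromide | Br[Mg]CCCCCc1ccccc1 | intermediate
3 | cyclohex‑2‑en‑1‑one | O=C1C=CCCC1 | starting material
4 | 2‑(benzyloxy)acetaldehyde | O=CCOCc1ccccc1 | starting material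
5 | (3S)‑2‑[2‑(benzyloxy)‑1‑hydroxyethyl]‑3‑(5‑phenylpentyl)cyclohexan‑1‑one | c1ccccc1CCCCC[C@H]2CCCC(=O)C2C(O)COCc2ccccc2 | intermediate
6 | TES ether of 5 | c1ccccc1CCCCC[C@H]2CCCC(=O)C2C(O[Si](CC)(CC)CC)COCc2ccccc2 | intermediate
7 | (3S)‑6‑hydroxy‑2‑[2‑(benzyloxy)‑1‑(triethylsilyloxy)ethyl]‑3‑(5‑phenylpentyl)cyclohexan‑1‑one | c1ccccc1CCCCC[C@H]2CCC(O)C(=O)C2C(O[Si](CC)(CC)CC)COCc2ccccc2 | intermediate
8 | 6‑TBS ether of 7 | c1ccccc1CCCCC[C@H]2CCC(O[Si](C)(C)C(C)(C)C)C(=O)C2C(O[Si](CC)(CC)CC)COCc2ccccc2 | intermediate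
9 | (3S)‑6‑(TBSO)‑2‑[2‑(benzyloxy)‑1‑hydroxyethyl]‑3‑(5‑phenylpentyl)cyclohexan‑1‑one | c1ccccc1CCCCC[C@H]2CCC(O[Si](C)(C)C(C)(C)C)C(=O)C2C(O)COCc2ccccc2 | intermediate
10 | (3S)‑6‑(TBSO)‑2‑[(benzyloxy)acetyl]‑3‑(5‑phenylpentyl)cyclohexan‑1‑one | c1ccccc1CCCCC[C@H]2CCC(O[Si](C)(C)C(C)(C)C)C(=O)C2C(=O)COCc2ccccc2 | intermediate
11 | (3S)‑2‑[(benzyloxy)acetyl]‑6‑(TBSO)‑3‑(5‑phenylpentyl)cyclohex‑1‑en‑1‑yl acetate | c1ccccc1CCCCC[C@H]2CCC(O[Si](C)(C)C(C)(C)C)C(OC(C)=O)=C2C(=O)COCc2ccccc2 | intermediate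
12 | (3S)‑2‑[2‑(benzyloxy)‑3‑oxobutanoyl]‑6‑(TBSO)‑3‑(5‑phenylpentyl)cyclohexan‑1‑one | c1ccccc1CCCCC[C@H]2CCC(O[Si](C)(C)C(C)(C)C)C(=O)C2C(=O)C(OCc2ccccc2)C(C)=O | intermediate
13 | (5S)‑3‑(benzyloxy)‑8‑(TBSO)‑2‑methyl‑5‑(5‑phenylpentyl)‑5,6,7,8‑tetrahydro‑4H‑chromen‑4‑one | Cc1oc2C(O[Si](C)(C)C(C)(C)C)CC[C@H](CCCCCc3ccccc3)c2c(=O)c1OCc1ccccc1 | intermediate
14 | (5S)‑8‑(TBSO)‑3‑hydroxy‑2‑methyl‑5‑(5‑phenylpentyl)‑5,6,7,8‑tetrahydro‑4H‑chromen‑4‑one | Cc1oc2C(O[Si](C)(C)C(C)(C)C)CC[C@H](CCCCCc3ccccc3)c2c(=O)c1O | intermediate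
15 | (5S)‑8‑(TBSO)‑3‑methoxy‑2‑methyl‑5‑(5‑phenylpentyl)‑5,6,7,8‑tetrahydro‑4H‑chromen‑4‑one | Cc1oc2C(O[Si](C)(C)C(C)(C)C)CC[C@H](CCCCCc3ccccc3)c2c(=O)c1OC | intermediate
16 | (5S)‑8‑hydroxy‑3‑methoxy‑2‑methyl‑5‑(5‑phenylpentyl)‑5,6,7,8‑tetrahydro‑4H‑chromen‑4‑one | Cc1oc2C(O)CC[C@H](CCCCCc3ccccc3)c2c(=O)c1OC | intermediate
17 | (5S)‑3‑methoxy‑2‑methyl‑5‑(5‑phenylpentyl)‑6,7‑dihydro‑4H‑chromene‑4,8(5H)‑dione | Cc1oc2C(=O)CC[C@H](CCCCCc3ccccc3)c2c(=O)c1OC | intermediate
18 | (5S,8R)‑8‑hydroxy‑3‑methoxy‑2‑methyl‑5‑(5‑phenylpentyl)‑5,6,7,8‑tetrahydro‑4H‑chromen‑4‑one | COc1c(C)oc2c(c1=O)[C@@H](CCCCCc1ccccc1)CC[C@H]2O | intermediate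
19 | (5S,8R)‑3,8‑dimethoxy‑2‑methyl‑5‑(5‑phenylpentyl)‑5,6,7,8‑tetrahydro‑4H‑chromen‑4‑one | COc1c(C)oc2c(c1=O)[C@@H](CCCCCc1ccccc1)CC[C@H]2OC | intermediate
20 | (5S,8R)‑1‑hydroxy‑3,8‑dimethoxy‑2‑methyl‑5‑(5‑phenylpentyl)‑5,6,7,8‑tetrahydroquinolin‑4(1H)‑one | COc1c(C)n(O)c2c(c1=O)[C@@H](CCCCCc1ccccc1)CC[C@H]2OC | intermediate
21 | Waltherione H, (5S,8R)‑1,3,8‑trimethoxy‑2‑methyl‑5‑(5‑phenylpentyl)‑5,6,7,8‑tetrahydroquinolin‑4(1H)‑one | COc1c(C)n(OC)c2c(c1=O)[C@@H](CCCCCc1ccccc1)CC[C@H]2OC | target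

Undefined centres in 5–13 (C2, carbinol, C8, or C4a, as applicable) are epimeric mixtures that are destroyed at Step 7 or Step 14.

## Totals
- Total steps: 18.
- Longest linear sequence: 18 steps from 1‑bromo‑5‑phenylpentane (17 from cyclohexenone).

## Three steps most likely to fail
1. **Step 15, KRED reduction.** No variant may give the cis (8R) alcohol, or the lipophilic substrate may be poorly soluble. Fallback: reduce 17 chemically (NaBH4 or L‑Selectride), separate the trans (8S) alcohol, and invert it by Mitsunobu reaction (p‑nitrobenzoic acid, DIAD, PPh3) followed by K2CO3/MeOH hydrolysis to give the cis (8R) alcohol.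
2. **Step 2, tandem ACA–aldol.** Residual Mg salts in the Grignard‑derived R2Zn can lower ee, and the α‑alkoxy aldehyde can give poor yield or dr. Fallback: use Grignard 2 directly in a Cu/Josiphos ACA to cyclohexenone (CuBr·SMe2, (R,S)‑Josiphos, t‑BuOMe, −75 °C) with TMSCl trapping. Isolate the regiodefined C1=C2 silyl enol ether, then do a TiCl4 Mukaiyama aldol with 4.
3. **Steps 17–18, N‑OH formation and O‑methylation.** Hydroxylamine ring exchange at the hindered fused pyranone may be slow, and methylation may give the 4‑OMe pyridine N‑oxide instead of the N‑OMe pyridone. Fallback: skip N‑OH and condense pyranone 19 directly with MeONH2·HCl in pyridine at 100 °C, so the N–OMe is formed in one step.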